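**The decision.** We would plan the spring flask on the low side of your forecast. Here are the flasks, the readings and what you asked.

| flask | E | Z | time |
|---|---|---|---|
| summer | 0.120 M | 6.00 × 10⁻⁴ M |  |
| noon | 0.0720 M | 6.00 × 10⁻⁴ M |  |
| winter | 0.120 M | 9.00 × 10⁻⁴ M |  |
| autumn | 0.180 M | 6.00 × 10⁻⁴ M |  |
| spring | 0.240 M | 2.00 × 10⁻⁴ M | 4.3 min |

| run | time / min | [X] / M |
|---|---|---|
| summer run | 0.17 | 0.0056 |
| summer run | 0.38 | 0.0123 |
| summer run | 0.86 | 0.0253 |
| summer run | 1.9 | 0.0467 |
| summer run | 4.3 | 0.0655 |
| noon run | 0.17 | 0.0055 |
| noon run | 0.38 | 0.0096 |
| noon run | 0.86 | 0.0206 |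
| noon run | 1.9 | 0.0378 |
| noon run | 4.3 | 0.0456 |
| winter run | 0.17 | 0.0080 |
| winter run | 0.38 | 0.0187 |
| winter run | 0.86 | 0.0375 |
| winter run | 1.9 | 0.0648 |
| winter run | 4.3 | 0.0792 |
| autumn run | 0.17 | 0.0062 |
| autumn run | 0.38 | 0.0139 |
| autumn run | 0.86 | 0.0261 |
| autumn run | 1.9 | 0.0513 |
| autumn run | 4.3 | 0.0768 |

(each reading ± 6 × 10⁻⁴ M)

- Overall: E -> X, with Z as catalyst.
- Constant volume, constant temperature.
- Readings of a species count what is bound in complexes too.
- An order is taken over about fifteen percent of the charge, up and down.

- the power of [Z] that the first rate follows, about the charge of the summer run; measure it at two percent of E made into X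
- the power of [E] that the first rate follows, about the charge of the summer run; measure it at two percent of E made into X (one fixed amount of X, the same in the runs compared)
- X in the spring run at 4.3 min, as a share of the E charged

**Our count.** The autumn run reads 128 at 4.3 min, and this number T, the X standing at that time per Z charged (a turnover number), is what we carry. At the same Z, noon gives 76.0 and summer 109. Noon to summer gains 33.2 for 0.0480 M more E, while summer to autumn gains 18.8 for 0.0600 M more, so added E buys less as the charge grows.

**Our number.** Spring has 2.00 × 10⁻⁴ M of Z, so the autumn count gives 0.0256 M of X, or 10.7% of its E. The winter run, with more Z at the E of summer, counts 88.0, fewer than summer. The spring flask differs from the autumn run in two settings, with more E and less Z, and in the runs above each of these went with a higher count, so we expect a little above that share.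

**Your forecast.** It says 14.5%, between 12% and 18.5%, with orders 1 in Z and 0.38 in E, holding that “the catalyst dies with time”. We share that view but not the number. Your share means a spring count of 174, higher than any run has read.

**The result.** The spring flask gives 11.5%. About the charge of the summer run, the orders are 1.0 in Z and 0.22 in E.

    Z + E ⇌ ZE, settled at all times (31.40 M⁻¹)
    ZE → X + Z (72.00 min⁻¹)
    ZE → Ez + E (0.1938 min⁻¹)
    X → Ju (0.1434 min⁻¹)

That share is a spring count of 138, a little above the 128 carried from autumn. The constants give 372 X made for each Z lost to Ez. The spring count is 37.1% of that ratio, and the winter count is 23.7% of it.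

(Readings and results stem from a simulated flask on assumed constants, noise included.)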